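**Plan**

- Numbering (farnesane): C1 = OCH2, C2=C3(Me) alkene, C4, C5, ring C6–C11 with C7 carrying the methylene, C10 the carbinol and C11 the CMe2 carbon.
- Cuts: the C1–O ether bond (coumarin), the C5–C4 bond (sulfone alkylation), the C10–O bond (iodolactonisation), and the ring bonds C6–C11 and C7–C8 ([4+2]).
- Forward: the cyclohexene ring comes from 4-methylpenta-1,3-diene and ethyl buta-2,3-dienoate; the acid is resolved; the bridged lactone ring is closed and later opened by hydride; the C5 sulfone is alkylated with an E C4–C1 bromide; the coumarin is joined last.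
- Enabling feature: the C10 oxygen and the C5 carbon on C6 are cis-1,3 across C11, so both fit into one γ-lactone bridging C6 and C10 (a 6-oxabicyclo[3.2.1]octan-7-one) made from a C9=C10 alkene.
- Stereochemistry: C6 from resolution of the cycloadduct acid; C10 relayed from C6 by the lactonisation; the 2E alkene from SeO2 oxidation of a prenyl ether, carried in the bromide.

Key step: step 5

Assumption: the salt of the (1R)-acid with one enantiomer of 1-phenylethylamine is taken to be the less soluble diastereomer; that enantiomer of the amine, found in a two-run screen, is used in step 3.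

**Route**

Step 1
Reactants: 1 4-methylpenta-1,3-diene; 2 ethyl buta-2,3-dienoate
Product: 3 racemic ethyl 2,2-dimethyl-6-methylenecyclohex-3-ene-1-carboxylate
Conditions: neat 1 (4 equiv), BHT (cat.), sealed tube, 130 °C
Reagents that add atoms: none
Why: Thermal Diels–Alder reaction across the conjugated C=C of the allenoate: the unsubstituted diene terminus (largest HOMO coefficient) bonds to the central allene carbon (largest LUMO coefficient), which puts the CMe2 carbon next to the ester-bearing carbon, leaves the remote allene C=C as the exocyclic methylene and creates C6 as a racemate.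

Step 2
Reactants: 3 racemic ethyl 2,2-dimethyl-6-methylenecyclohex-3-ene-1-carboxylate
Product: 4 racemic 2,2-dimethyl-6-methylenecyclohex-3-ene-1-carboxylic acid
Conditions: LiOH·H2O (4 equiv), THF/MeOH/H2O, 40 °C; then 1 M HCl, 0 °C
Reagents that add atoms: lithium hydroxide, [Li+].[OH-]
Why: Saponification by acyl substitution with hydroxide under mild warming, chosen so that hydrolysis outruns base-induced migration of the methylene into conjugation; loss of configuration at C6 is of no consequence at the racemic stage.

Step 3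
Reactants: 4 racemic 2,2-dimethyl-6-methylenecyclohex-3-ene-1-carboxylic acid; 5 1-phenylethylamine, its enantiomer chosen so that the (1R)-acid salt crystallises
Product: 6 1-phenylethanaminium (1R)-2,2-dimethyl-6-methylenecyclohex-3-ene-1-carboxylate
Conditions: 5 (0.5 equiv), acetone, reflux → 4 °C; recrystallise to constant rotation
Reagents that add atoms: none
Why: Classical resolution: half an equivalent of the chiral amine precipitates the less soluble diastereomeric salt, which is recrystallised to constant rotation, and this fixes the absolute configuration at C6 (R).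

Step 4
Reactants: 6 1-phenylethanaminium (1R)-2,2-dimethyl-6-methylenecyclohex-3-ene-1-carboxylate
Product: 7 (1R)-2,2-dimethyl-6-methylenecyclohex-3-ene-1-carboxylic acid
Conditions: 1 M HCl, Et2O, 0 °C
Reagents that add atoms: none
Why: Simple proton transfer from mineral acid liberates the carboxylic acid, and the cold two-phase conditions leave the stereocentre and the acid-sensitive methylene untouched.

Step 5
Reactants: 7 (1R)-2,2-dimethyl-6-methylenecyclohex-3-ene-1-carboxylic acid
Product: 8 (1R,4R,5R)-4-iodo-8,8-dimethyl-2-methylene-6-oxabicyclo[3.2.1]octan-7-one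
Conditions: I2 (3 equiv), KI (6 equiv), NaHCO3 (3 equiv), H2O/CH2Cl2, 0 °C → rt, dark
Reagents that add atoms: iodine, II
Why: Iodine adds reversibly to the C9=C10 alkene on the face away from the axial C6 carboxylate, and the carboxylate oxygen opens the iodonium ion at C10 with inversion, so the C10–O and C9–I bonds form anti to each other and a γ-lactone bridges C6 and C10. The closest known reaction is the iodolactonisation of cyclohex-3-ene-1-carboxylic acids to 4-iodo-6-oxabicyclo[3.2.1]octan-7-ones. The five-membered lactone ring (C5, O, C10, C11, C6) closes in 5-exo mode with respect to the iodonium bond, the C9–I bond staying outside the new ring. The C10 configuration is dictated by the C6 stereocentre, because the one-carbon tether can deliver oxygen only to the ring face that carries the carboxyl group, which makes C10–O cis to C5; the C9 configuration follows from anti opening and is erased in step 6. The step needs the ring alkene to react in preference to the more electron-rich exocyclic methylene: iodonium formation is reversible at both alkenes in the presence of excess iodide, the methylene can be captured only by a slow 4-exo closure to a strained β-lactone, and the axial carboxylate conformer needed for attack at C10 is favoured by allylic strain against the methylene. The two-phase medium withdraws the neutral iodolactone from the basic aqueous layer as it forms.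

Step 6
Reactants: 8 (1R,4R,5R)-4-iodo-8,8-dimethyl-2-methylene-6-oxabicyclo[3.2.1]octan-7-one
Product: 9 (1R,5S)-8,8-dimethyl-2-methylene-6-oxabicyclo[3.2.1]octan-7-one
Conditions: n-Bu3SnH (1.3 equiv), AIBN (cat.), toluene, 80 °C
Reagents that add atoms: none
Why: Radical chain dehalogenation by tin hydride: the secondary C9 radical abstracts hydrogen faster than it can add to the remote methylene, so the iodine marker is removed without touching the lactone or either remaining stereocentre.

Step 7
Reactants: 9 (1R,5S)-8,8-dimethyl-2-methylene-6-oxabicyclo[3.2.1]octan-7-one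
Product: 10 (1S,3R)-3-(hydroxymethyl)-2,2-dimethyl-4-methylenecyclohexan-1-ol
Conditions: LiAlH4 (2 equiv), THF, 0 °C → rt; H2O/15% NaOH work-up
Reagents that add atoms: none
Why: Hydride reduction of the lactone to the diol cleaves only the acyl C–O bond, so the C10–O bond and the C6 centre keep the cis relationship set in step 5.

Step 8
Reactants: 10 (1S,3R)-3-(hydroxymethyl)-2,2-dimethyl-4-methylenecyclohexan-1-ol
Product: 11 tert-butyl{[(1S,3R)-3-({[tert-butyl(dimethyl)silyl]oxy}methyl)-2,2-dimethyl-4-methylenecyclohexyl]oxy}dimethylsilane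
Conditions: TBSOTf (2.5 equiv), 2,6-lutidine (4 equiv), CH2Cl2, −78 → 0 °C
Reagents that add atoms: tert-butyldimethylsilyl trifluoromethanesulfonate, CC(C)(C)[Si](C)(C)OS(=O)(=O)C(F)(F)F
Why: Silyl triflate silylation is strong enough for the neopentyl-type secondary alcohol; C10–O must be capped because a free C10 hydroxyl would displace any leaving group at C5 to give a bridged tetrahydrofuran.

Step 9
Reactants: 11 tert-butyl{[(1S,3R)-3-({[tert-butyl(dimethyl)silyl]oxy}methyl)-2,2-dimethyl-4-methylenecyclohexyl]oxy}dimethylsilane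
Product: 12 [(1R,3S)-3-{[tert-butyl(dimethyl)silyl]oxy}-2,2-dimethyl-6-methylenecyclohexyl]methanol
Conditions: HF·pyridine, pyridine, THF, 0 °C
Reagents that add atoms: none
Why: Selective desilylation: buffered HF·pyridine cleaves the primary silyl ether much faster than the secondary one that is shielded by the gem-dimethyl group.

Step 10
Reactants: 12 [(1R,3S)-3-{[tert-butyl(dimethyl)silyl]oxy}-2,2-dimethyl-6-methylenecyclohexyl]methanol
Product: 13 tert-butyl({(1S,3R)-2,2-dimethyl-4-methylene-3-[(phenylsulfanyl)methyl]cyclohexyl}oxy)dimethylsilane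
Conditions: PhSSPh (1.5 equiv), n-Bu3P (1.5 equiv), pyridine, rt → 50 °C
Reagents that add atoms: diphenyl disulfide, c1ccc(SSc2ccccc2)cc1
Why: Phosphine–disulfide (Hata) thioetherification: the alkoxyphosphonium ion of the primary alcohol is displaced by thiophenoxide in an SN2 step that does not involve the stereocentres.

Step 11
Reactants: 13 tert-butyl({(1S,3R)-2,2-dimethyl-4-methylene-3-[(phenylsulfanyl)methyl]cyclohexyl}oxy)dimethylsilane
Product: 15 tert-butyl({(1S,3R)-2,2-dimethyl-4-methylene-3-[(phenylsulfonyl)methyl]cyclohexyl}oxy)dimethylsilane, via sulfoxide 14 (not isolated)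
Conditions: (NH4)6Mo7O24·4H2O (10 mol %), 30% aq. H2O2 (4 equiv), EtOH, 0 °C → rt
Reagents that add atoms: hydrogen peroxide, OO
Why: Molybdate-catalysed peroxide oxidation takes the sulfide through the sulfoxide to the sulfone, sulfur being oxidised far faster than the isolated 1,1-disubstituted alkene.

Step 12
Reactants: 16 3-methylbut-2-en-1-ol
Product: 17 tert-butyldimethyl[(3-methylbut-2-en-1-yl)oxy]silane
Conditions: TBSCl, imidazole, CH2Cl2, 0 °C → rt
Reagents that add atoms: tert-butyldimethylsilyl chloride, CC(C)(C)[Si](C)(C)Cl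
Why: Standard silylation of a primary allylic alcohol with the silyl chloride and imidazole.

Step 13
Reactants: 17 tert-butyldimethyl[(3-methylbut-2-en-1-yl)oxy]silane
Product: 18 (2E)-4-{[tert-butyl(dimethyl)silyl]oxy}-2-methylbut-2-en-1-ol
Conditions: SeO2 (0.5 equiv), t-BuOOH (3 equiv), CH2Cl2, 0 °C → rt
Reagents that add atoms: selenium dioxide, O=[Se]=O (oxygen carrier); tert-butyl hydroperoxide, CC(C)(C)OO (terminal oxidant)
Why: SeO2-catalysed allylic oxidation (ene reaction followed by [2,3]-sigmatropic shift) hydroxylates the methyl group trans to the chain of a trisubstituted alkene, which fixes the E geometry needed at C2=C3.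

Step 14
Reactants: 18 (2E)-4-{[tert-butyl(dimethyl)silyl]oxy}-2-methylbut-2-en-1-ol
Product: 19 {[(2E)-4-bromo-3-methylbut-2-en-1-yl]oxy}(tert-butyl)dimethylsilane
Conditions: CBr4 (1.3 equiv), PPh3 (1.3 equiv), CH2Cl2, −20 → 0 °C
Reagents that add atoms: carbon tetrabromide, BrC(Br)(Br)Br
Why: Appel bromination converts the primary allylic alcohol to the bromide by SN2 displacement of the oxyphosphonium group without allylic transposition or loss of the E geometry.

Step 15
Reactants: 15 tert-butyl({(1S,3R)-2,2-dimethyl-4-methylene-3-[(phenylsulfonyl)methyl]cyclohexyl}oxy)dimethylsilane; 19 {[(2E)-4-bromo-3-methylbut-2-en-1-yl]oxy}(tert-butyl)dimethylsilane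
Product: 21 tert-butyl({(1S,3R)-3-[(3E)-5-{[tert-butyl(dimethyl)silyl]oxy}-3-methyl-1-(phenylsulfonyl)pent-3-en-1-yl]-2,2-dimethyl-4-methylenecyclohexyl}oxy)dimethylsilane, via lithiated sulfone 20 (not isolated)
Conditions: n-BuLi (1.1 equiv), THF/DMPU, −78 °C; then 19 (1.3 equiv), −78 → −20 °C
Reagents that add atoms: none
Why: Alkylation of an α-sulfonyl carbanion (Julia-type fragment coupling): the lithiated sulfone attacks the primary allylic bromide in SN2 fashion to form the C5–C4 bond, and the new centre at C5 is of no consequence because the sulfonyl group is removed next.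

Step 16
Reactants: 21 tert-butyl({(1S,3R)-3-[(3E)-5-{[tert-butyl(dimethyl)silyl]oxy}-3-methyl-1-(phenylsulfonyl)pent-3-en-1-yl]-2,2-dimethyl-4-methylenecyclohexyl}oxy)dimethylsilane
Product: 22 tert-butyl({(1S,3R)-3-[(3E)-5-{[tert-butyl(dimethyl)silyl]oxy}-3-methylpent-3-en-1-yl]-2,2-dimethyl-4-methylenecyclohexyl}oxy)dimethylsilane
Conditions: Na(Hg) (6% Na), Na2HPO4, MeOH/THF, −20 → 0 °C
Reagents that add atoms: none
Why: Reductive desulfonylation by electron transfer from sodium amalgam in buffered methanol replaces the C5–S bond by C–H and leaves the silyl ethers and both alkenes intact.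

Step 17
Reactants: 22 tert-butyl({(1S,3R)-3-[(3E)-5-{[tert-butyl(dimethyl)silyl]oxy}-3-methylpent-3-en-1-yl]-2,2-dimethyl-4-methylenecyclohexyl}oxy)dimethylsilane
Product: 23 (1S,3R)-3-[(3E)-5-hydroxy-3-methylpent-3-en-1-yl]-2,2-dimethyl-4-methylenecyclohexan-1-ol
Conditions: TBAF (5 equiv), THF, rt → 50 °C
Reagents that add atoms: none
Why: Fluoride-mediated desilylation removes both silyl ethers, the hindered secondary one needing gentle warming, under conditions to which the diene-diol is inert.

Step 18
Reactants: 24 2-hydroxy-6-methylbenzoic acid (6-methylsalicylic acid)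
Product: 25 1-(2-hydroxy-6-methylphenyl)ethanone
Conditions: MeLi (3.5 equiv), THF, 0 °C → rt; then 1 M HCl, 0 °C
Reagents that add atoms: methyllithium, [Li]C
Why: Addition of MeLi to the lithium carboxylate gives a stable dilithio gem-diolate that cannot add a second equivalent and collapses to the methyl ketone on acidic work-up.

Step 19
Reactants: 25 1-(2-hydroxy-6-methylphenyl)ethanone
Product: 27 4-hydroxy-5-methyl-2H-chromen-2-one, via keto ester 26 (not isolated)
Conditions: NaH (4 equiv), (EtO)2CO, toluene, 110 °C; then 1 M HCl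
Reagents that add atoms: diethyl carbonate, CCOC(=O)OCC
Why: Claisen-type C-acylation of the ketone enolate by diethyl carbonate followed by lactonisation onto the phenoxide is the standard route from 2-hydroxyacetophenones to 4-hydroxycoumarins.

Step 20
Reactants: 23 (1S,3R)-3-[(3E)-5-hydroxy-3-methylpent-3-en-1-yl]-2,2-dimethyl-4-methylenecyclohexan-1-ol; 27 4-hydroxy-5-methyl-2H-chromen-2-one
Product: 28 4-{[(2E)-5-[(1R,3S)-3-hydroxy-2,2-dimethyl-6-methylenecyclohexyl]-3-methylpent-2-en-1-yl]oxy}-5-methyl-2H-chromen-2-one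
Conditions: PPh3 (1.3 equiv), DIAD (1.3 equiv), THF, 0 °C → rt
Reagents that add atoms: none
Why: Mitsunobu etherification: the acidic 4-hydroxycoumarin is alkylated on O4 by the alkoxyphosphonium ion of the primary allylic alcohol with direct SN2 regiochemistry, while the hindered secondary C10 alcohol is not activated.

**Compound list**

1 | 4-methylpenta-1,3-diene | CC(C)=CC=C | starting material
2 | ethyl buta-2,3-dienoate | C=C=CC(=O)OCC | starting material
3 | racemic ethyl 2,2-dimethyl-6-methylenecyclohex-3-ene-1-carboxylate | C=C1CC=CC(C)(C)C1C(=O)OCC | intermediate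
4 | racemic 2,2-dimethyl-6-methylenecyclohex-3-ene-1-carboxylic acid | C=C1CC=CC(C)(C)C1C(=O)O | intermediate
5 | 1-phenylethylamine (one enantiomer, drawn without its configuration here and in salt 6) | CC(N)c1ccccc1 | starting material
6 | 1-phenylethanaminium (1R)-2,2-dimethyl-6-methylenecyclohex-3-ene-1-carboxylate | C=C1CC=CC(C)(C)[C@@H]1C(=O)[O-].CC([NH3+])c1ccccc1 | intermediate
7 | (1R)-2,2-dimethyl-6-methylenecyclohex-3-ene-1-carboxylic acid | C=C1CC=CC(C)(C)[C@@H]1C(=O)O | intermediate
8 | (1R,4R,5R)-4-iodo-8,8-dimethyl-2-methylene-6-oxabicyclo[3.2.1]octan-7-one | C=C1C[C@@H](I)[C@@H]2OC(=O)[C@H]1C2(C)C | intermediate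
9 | (1R,5S)-8,8-dimethyl-2-methylene-6-oxabicyclo[3.2.1]octan-7-one | C=C1CC[C@@H]2OC(=O)[C@H]1C2(C)C | intermediate
10 | (1S,3R)-3-(hydroxymethyl)-2,2-dimethyl-4-methylenecyclohexan-1-ol | C=C1CC[C@H](O)C(C)(C)[C@@H]1CO | intermediate
11 | tert-butyl{[(1S,3R)-3-({[tert-butyl(dimethyl)silyl]oxy}methyl)-2,2-dimethyl-4-methylenecyclohexyl]oxy}dimethylsilane | C=C1CC[C@H](O[Si](C)(C)C(C)(C)C)C(C)(C)[C@@H]1CO[Si](C)(C)C(C)(C)C | intermediate
12 | [(1R,3S)-3-{[tert-butyl(dimethyl)silyl]oxy}-2,2-dimethyl-6-methylenecyclohexyl]methanol | C=C1CC[C@H](O[Si](C)(C)C(C)(C)C)C(C)(C)[C@@H]1CO | intermediate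
13 | tert-butyl({(1S,3R)-2,2-dimethyl-4-methylene-3-[(phenylsulfanyl)methyl]cyclohexyl}oxy)dimethylsilane | C=C1CC[C@H](O[Si](C)(C)C(C)(C)C)C(C)(C)[C@@H]1CSc1ccccc1 | intermediate
14 | tert-butyl({(1S,3R)-2,2-dimethyl-4-methylene-3-[(phenylsulfinyl)methyl]cyclohexyl}oxy)dimethylsilane (both configurations at sulfur) | C=C1CC[C@H](O[Si](C)(C)C(C)(C)C)C(C)(C)[C@@H]1CS(=O)c1ccccc1 | intermediate
15 | tert-butyl({(1S,3R)-2,2-dimethyl-4-methylene-3-[(phenylsulfonyl)methyl]cyclohexyl}oxy)dimethylsilane | C=C1CC[C@H](O[Si](C)(C)C(C)(C)C)C(C)(C)[C@@H]1CS(=O)(=O)c1ccccc1 | intermediate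
16 | 3-methylbut-2-en-1-ol | CC(C)=CCO | starting material
17 | tert-butyldimethyl[(3-methylbut-2-en-1-yl)oxy]silane | CC(C)=CCO[Si](C)(C)C(C)(C)C | intermediate
18 | (2E)-4-{[tert-butyl(dimethyl)silyl]oxy}-2-methylbut-2-en-1-ol | OC/C(C)=C/CO[Si](C)(C)C(C)(C)C | intermediate
19 | {[(2E)-4-bromo-3-methylbut-2-en-1-yl]oxy}(tert-butyl)dimethylsilane | BrC/C(C)=C/CO[Si](C)(C)C(C)(C)C | intermediate
20 | {[(1R,3S)-3-{[tert-butyl(dimethyl)silyl]oxy}-2,2-dimethyl-6-methylenecyclohexyl](phenylsulfonyl)methyl}lithium | C=C1CC[C@H](O[Si](C)(C)C(C)(C)C)C(C)(C)[C@@H]1C([Li])S(=O)(=O)c1ccccc1 | intermediate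
21 | tert-butyl({(1S,3R)-3-[(3E)-5-{[tert-butyl(dimethyl)silyl]oxy}-3-methyl-1-(phenylsulfonyl)pent-3-en-1-yl]-2,2-dimethyl-4-methylenecyclohexyl}oxy)dimethylsilane (both configurations at the sulfonyl-bearing carbon) | C=C1CC[C@H](O[Si](C)(C)C(C)(C)C)C(C)(C)[C@@H]1C(C/C(C)=C/CO[Si](C)(C)C(C)(C)C)S(=O)(=O)c1ccccc1 | intermediate
22 | tert-butyl({(1S,3R)-3-[(3E)-5-{[tert-butyl(dimethyl)silyl]oxy}-3-methylpent-3-en-1-yl]-2,2-dimethyl-4-methylenecyclohexyl}oxy)dimethylsilane | C=C1CC[C@H](O[Si](C)(C)C(C)(C)C)C(C)(C)[C@@H]1CC/C(C)=C/CO[Si](C)(C)C(C)(C)C | intermediate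
23 | (1S,3R)-3-[(3E)-5-hydroxy-3-methylpent-3-en-1-yl]-2,2-dimethyl-4-methylenecyclohexan-1-ol | C=C1CC[C@H](O)C(C)(C)[C@@H]1CC/C(C)=C/CO | intermediate
24 | 2-hydroxy-6-methylbenzoic acid (6-methylsalicylic acid) | Cc1cccc(O)c1C(=O)O | starting material
25 | 1-(2-hydroxy-6-methylphenyl)ethanone | CC(=O)c1c(C)cccc1O | intermediate
26 | ethyl 3-(2-hydroxy-6-methylphenyl)-3-oxopropanoate | CCOC(=O)CC(=O)c1c(C)cccc1O | intermediate
27 | 4-hydroxy-5-methyl-2H-chromen-2-one | Cc1cccc2oc(=O)cc(O)c12 | intermediate
28 | 4-{[(2E)-5-[(1R,3S)-3-hydroxy-2,2-dimethyl-6-methylenecyclohexyl]-3-methylpent-2-en-1-yl]oxy}-5-methyl-2H-chromen-2-one (CNP0172901.1) | C=C1CC[C@H](O)C(C)(C)[C@@H]1CC/C(C)=C/COc1cc(=O)oc2cccc(C)c12 | target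

**Count**

Total steps: 20. Longest linear sequence: 15 steps (steps 1–11, 15, 16, 17 and 20); steps 12–14 and 18–19 are side branches.

**Steps most likely to fail**

1. Step 1. The diene has to force its cis-methyl group into the s-cis geometry, so the cycloaddition may be slower than thermal oligomerisation of the allenoate or stepwise [2+2] addition. The fallback sets out from 2 and comes back at 4, building the ring without a cycloaddition. Conjugate addition of lithium diallylcuprate ((CH2=CHCH2)2CuLi, TMSCl, THF, −78 °C) to the central allene carbon should give ethyl 3-methylenehex-5-enoate F1. Transesterification with 3-methylbut-2-en-1-ol 16 (Ti(OiPr)4 cat., toluene, 100 °C) gives 3-methylbut-2-en-1-yl 3-methylenehex-5-enoate F2. Ireland–Claisen rearrangement (LDA, TMSCl, THF, −78 °C → rt) installs the 1,1-dimethylallyl group next to the carboxyl and gives 2-(2-methylbut-3-en-2-yl)-3-methylenehex-5-enoic acid F3. Ring-closing metathesis with the second-generation Grubbs catalyst (H2IMes)(PCy3)Cl2Ru=CHPh in CH2Cl2 at 40 °C then forms the C9=C10 bond and delivers racemic acid 4.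

2. Step 5. An iodonium ion may be captured at the exocyclic methylene (4-exo closure or hydration). Closure at C10 may also be slow and reversible, because C10 is flanked by the quaternary C11 and the incoming iodine sits syn-axial to a C11 methyl group. The fallback sets out from 7 and comes back at 9, replacing the halonium ion by a seleniranium ion. Phenylselenolactonisation (PhSeCl, Et3N, CH2Cl2, −78 °C → rt), in which the electrophile adds reversibly and migrates between the two alkenes until the 5-exo closure takes place, should give (1R,4R,5R)-8,8-dimethyl-2-methylene-4-(phenylselanyl)-6-oxabicyclo[3.2.1]octan-7-one F4. Reduction with n-Bu3SnH and AIBN in toluene at 110 °C removes the selenium and gives lactone 9.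

3. Step 3. The two diastereomeric salts may not differ enough in solubility, so crystallisation may fail to enrich the (1R)-acid. The fallback sets out from 4 and (R)-1-phenylethylamine F7 and comes back at 8, using covalent diastereomers. Amide coupling (EDC·HCl, HOBt, CH2Cl2) should give (1R)-2,2-dimethyl-6-methylene-N-[(1R)-1-phenylethyl]cyclohex-3-ene-1-carboxamide F5 and (1S)-2,2-dimethyl-6-methylene-N-[(1R)-1-phenylethyl]cyclohex-3-ene-1-carboxamide F6, which are separated by chromatography on silica. Iodolactonisation of the amide F5 (I2, THF/H2O, rt) runs through O-cyclisation to an iminium lactone, whose hydrolysis expels the amine and gives iodolactone 8 directly.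

**Further compounds**

F1 | step 1 | ethyl 3-methylenehex-5-enoate | C=CCC(=C)CC(=O)OCC
F2 | step 1 | 3-methylbut-2-en-1-yl 3-methylenehex-5-enoate | C=CCC(=C)CC(=O)OCC=C(C)C
F3 | step 1 | 2-(2-methylbut-3-en-2-yl)-3-methylenehex-5-enoic acid | C=CCC(=C)C(C(=O)O)C(C)(C)C=C
F4 | step 5 | (1R,4R,5R)-8,8-dimethyl-2-methylene-4-(phenylselanyl)-6-oxabicyclo[3.2.1]octan-7-one | C=C1C[C@@H]([Se]c2ccccc2)[C@@H]2OC(=O)[C@H]1C2(C)C
F5 | step 3 | (1R)-2,2-dimethyl-6-methylene-N-[(1R)-1-phenylethyl]cyclohex-3-ene-1-carboxamide | C=C1CC=CC(C)(C)[C@@H]1C(=O)N[C@H](C)c1ccccc1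
F6 | step 3 | (1S)-2,2-dimethyl-6-methylene-N-[(1R)-1-phenylethyl]cyclohex-3-ene-1-carboxamide | C=C1CC=CC(C)(C)[C@H]1C(=O)N[C@H](C)c1ccccc1
F7 | step 3 | (R)-1-phenylethylamine | C[C@@H](N)c1ccccc1
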